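## Retrosynthetic overview

1. **Feature:** the terminal rings A and D are 2-propanoyl-6,6-dimethylcyclohexane-1,3,5-triones joined to the core through C4. In each, carbonyl C1 lies between the quaternary C6 (CMe2) and the acyl-bearing C2, so cutting C1–C2 unfolds the ring into a methyl 2,2-dimethyl-3,5,7-trioxononanoate chain (ester carbon = ring C1, chain C6 = ring C2, chain C4 = ring C4).
2. Target ⇒ hydrogenolysis of six benzyl ethers on aromatic rings B and C ⇒ hexabenzyl ether ⇒ double Dieckmann closure (C1–C2 of rings A and D) ⇒ core carrying two open triketo ester arms.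
3. Arms ⇒ alkylation at chain C4 of a β-diketone by a bis(bromomethyl) core. The chain C7 ketone is masked as a 1,3-dithiane so that C4 is the only doubly activated carbon. A sulfur mask is preferred to an isoxazole because the amino-enone from N–O cleavage would condense with the C3 ketone (4-pyridone), and hydrogenative opening would strip the benzyl ethers.
4. Core ⇒ flopropione is formylated first, so only one ring carbon remains for the formaldehyde coupling and only the dimer can form. Benzylation and CHO → CH2OH → CH2Br follow.
5. Ring order: B and C are bought as flopropione; A and D are closed together in the penultimate step.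

Key step: step 12

Assumption: 18 and 19 are handled as mixtures of diastereomers and keto–enol tautomers, because chain C4 of each arm is a configurationally labile stereocentre that becomes sp2 in step 12. The target has no stereocentre and is drawn as one enol tautomer.

## Route

Step 1
Reactants: 1 flopropione
Product: 3 2,4,6-trihydroxy-3-propanoylbenzaldehyde, via aryl iminium chloride 2 (not isolated)
Conditions: POCl3 (1.1 equiv), DMF (1.3 equiv), EtOAc, 0 °C → rt; then H2O, 50 °C
Reagents that add atoms: N,N-dimethylformamide CN(C)C=O; water O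
Why: Vilsmeier–Haack formylation, in which the two free ring positions of 1 are equivalent and strongly activated, and the first iminium group deactivates the ring so that about one equivalent of reagent should stop at monoformylation and leave a single free ring carbon.

Step 2
Reactants: 3 2,4,6-trihydroxy-3-propanoylbenzaldehyde (2 equiv); 4 formaldehyde (37% aq., 1 equiv)
Product: 6 3,3'-methylenebis(2,4,6-trihydroxy-5-propanoylbenzaldehyde), via hydroxymethyl adduct 5 (not isolated)
Conditions: NaOAc, AcOH, 70 °C
Reagents that add atoms: none
Why: Hydroxymethylation, loss of water and Friedel–Crafts-type capture by a second molecule of 3 is the standard formaldehyde coupling of acylphloroglucinols, and with only one unsubstituted ring carbon per molecule no oligomer can grow beyond the dimer.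

Step 3
Reactants: 6 3,3'-methylenebis(2,4,6-trihydroxy-5-propanoylbenzaldehyde)
Product: 7 3,3'-methylenebis[2,4,6-tris(benzyloxy)-5-propanoylbenzaldehyde]
Conditions: BnBr (9 equiv), K2CO3 (9 equiv), DMF, 60 °C
Reagents that add atoms: benzyl bromide BrCc1ccccc1
Why: Williamson etherification in a dipolar aprotic solvent favours O- over C-alkylation of the phenolates, no ring C–H is left for C-benzylation, and heat with excess reagent overcomes the carbonyl chelation of the hydroxyls.

Step 4
Reactants: 7 3,3'-methylenebis[2,4,6-tris(benzyloxy)-5-propanoylbenzaldehyde]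
Product: 8 hexa-O-benzyl diol (both CHO groups of 7 reduced to CH2OH)
Conditions: NaBH4 (1.1 equiv), THF–MeOH, −20 → 0 °C
Reagents that add atoms: none
Why: Chemoselective borohydride reduction, since the aldehydes react much faster than the ethyl ketones, which are shielded by two ortho benzyloxy groups and twisted out of the ring plane.

Step 5
Reactants: 8 hexa-O-benzyl diol
Product: 9 hexa-O-benzyl bis(bromomethyl) core (both CH2OH groups of 8 converted to CH2Br)
Conditions: CBr4 (2.6 equiv), PPh3 (2.6 equiv), CH2Cl2, 0 °C; short silica plug, used at once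
Reagents that add atoms: carbon tetrabromide BrC(Br)(Br)Br
Why: The Appel reaction converts primary benzylic alcohols to bromides under neutral conditions that spare benzyl ethers, and the electron-rich bromide cannot self-alkylate because every ring position is occupied.

Step 6
Reactants: 10 dimethyl 2,2-dimethylmalonate
Product: 11 3-methoxy-2,2-dimethyl-3-oxopropanoic acid
Conditions: KOH (1.0 equiv), MeOH, rt; then 1 M HCl
Reagents that add atoms: potassium hydroxide [K+].[OH-]
Why: Mono-saponification with one equivalent of hydroxide, the carboxylate formed first protecting the remaining hindered ester from further attack.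

Step 7
Reactants: 11 3-methoxy-2,2-dimethyl-3-oxopropanoic acid
Product: 12 methyl 3-chloro-2,2-dimethyl-3-oxopropanoate
Conditions: (COCl)2 (1.2 equiv), DMF (cat.), CH2Cl2, 0 °C → rt; evaporation
Reagents that add atoms: oxalyl chloride O=C(Cl)C(=O)Cl
Why: DMF-catalysed acid chloride formation with oxalyl chloride, clean here because the quaternary α-carbon excludes ketene formation.

Step 8
Reactants: 13 hex-3-yn-2-one; 14 propane-1,3-dithiol
Product: 15 1-(2-ethyl-1,3-dithian-2-yl)propan-2-one
Conditions: NaOMe (0.2 equiv), MeOH–CH2Cl2, −10 → 0 °C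
Reagents that add atoms: none
Why: Base-catalysed double conjugate (thia-Michael) addition of a dithiol to an ynone places both sulfur atoms on the β-carbon and so delivers hexane-2,4-dione masked regiospecifically at its ethyl ketone.

Step 9
Reactants: 15 1-(2-ethyl-1,3-dithian-2-yl)propan-2-one (2 equiv); 12 methyl 3-chloro-2,2-dimethyl-3-oxopropanoate (1 equiv)
Product: 17 methyl 6-(2-ethyl-1,3-dithian-2-yl)-2,2-dimethyl-3,5-dioxohexanoate, via lithium enolate 16 (not isolated)
Conditions: LiN(SiMe3)2 (2.0 equiv), THF, −78 °C; then 12, −78 → 0 °C; aq. NH4Cl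
Reagents that add atoms: none
Why: Kinetic deprotonation takes the methyl group rather than the neopentyl-type CH2 beside the dithiane, and Claisen-type C-acylation of the lithium enolate by the non-enolisable acid chloride gives the β-diketone, whose acidic proton is absorbed by the second enolate equivalent.

Step 10
Reactants: 9 hexa-O-benzyl bis(bromomethyl) core (1 equiv); 17 methyl 6-(2-ethyl-1,3-dithian-2-yl)-2,2-dimethyl-3,5-dioxohexanoate (2.3 equiv)
Product: 18 hexa-O-benzyl core with two dithiane-masked arms (each benzylic CH2 bonded to chain C4 of a unit of 17)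
Conditions: K2CO3 (3 equiv), DMF, 0 °C → rt
Reagents that add atoms: none
Why: C-alkylation of a β-diketone enolate with a benzylic halide, unambiguous in site because with C7 masked only C4 lies between two carbonyls, and the crowded monoalkylated carbon should not react a second time.

Step 11
Reactants: 18 hexa-O-benzyl core with two dithiane-masked arms
Product: 19 hexa-O-benzyl core with two methyl 2,2-dimethyl-3,5,7-trioxononanoate arms attached through C4
Conditions: PhI(OCOCF3)2 (3 equiv), MeCN–THF–H2O, 0 °C, short reaction time; aq. Na2S2O3, pH 7 buffer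
Reagents that add atoms: water O
Why: Oxidative dithiane hydrolysis with a hypervalent iodine reagent attacks sulfur far faster than benzyl ethers, ketones or enols, and a brief reaction in a cold water-rich medium frees the C7 ketones without the dehydrating acid that would turn a 1,3,5-triketone into a γ-pyrone.

Step 12
Reactants: 19 hexa-O-benzyl core with two methyl 2,2-dimethyl-3,5,7-trioxononanoate arms
Product: 21 hexa-O-benzyl ether of the target, via tetrasodium enolate salt 20 (not isolated)
Conditions: NaOMe (10 equiv), MeOH–THF, 0 → 45 °C; then cold 1 M HCl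
Reagents that add atoms: none
Why: Methoxide removes a proton from chain C6 of each arm, the unsubstituted and most acidic methylene between the C5 and C7 carbonyls, and this carbanion adds to ester carbon C1 and expels methoxide to make the ring C1–C2 bond. This is a Dieckmann (intramolecular Claisen) condensation of a 3,5,7-triketo ester, the reaction type that converts such esters into 2-acylcyclohexane-1,3,5-triones and acylphloroglucinols. Ring A and ring D each close in the 6-(enolexo)-exo-trig mode, assisted by the gem-dimethyl group, which also keeps the ester from enolising. No stereocentre is created, and the two labile C4 centres of 19 become sp2 as the new rings enolise. For site selectivity, chain C4 could only form a four-membered ring, chain C8 (a possible aldol donor towards C3) is not deprotonated by methoxide, and attack of the C5 enolate oxygen on the ester gives a δ-enol lactone that methoxide reopens, so the reversible manifold should drain into the doubly deprotonated triones of 20. The C3 ketone is guarded against retro-Claisen cleavage by its two branched neighbours and its enolate character, and the benzyl ethers stop the phenols from adding to C3 or C5 (chromene formation) and from starting base-induced exchange of the methylene-linked rings.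

Step 13
Reactants: 21 hexa-O-benzyl ether of the target
Product: 22 target CNP0541376.0
Conditions: H2 (1 atm), 10% Pd/C, THF–MeOH, rt
Reagents that add atoms: none
Why: Catalytic hydrogenolysis of aryl benzyl ethers under neutral conditions leaves the chelated aryl ketones, the enolised triones and the CH2 bridges untouched, and the absence of acid or base avoids scrambling of the methylene-linked rings.

## Compound list

1 | flopropione, 1-(2,4,6-trihydroxyphenyl)propan-1-one | CCC(=O)c1c(O)cc(O)cc1O | starting material
2 | aryl iminium chloride (ArCH=NMe2+ Cl−, precursor of 3) | CCC(=O)c1c(O)cc(O)c(C=[N+](C)C)c1O.[Cl-] | intermediate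
3 | 2,4,6-trihydroxy-3-propanoylbenzaldehyde | CCC(=O)c1c(O)cc(O)c(C=O)c1O | intermediate
4 | formaldehyde | C=O | starting material
5 | 2,4,6-trihydroxy-3-(hydroxymethyl)-5-propanoylbenzaldehyde | CCC(=O)c1c(O)c(CO)c(O)c(C=O)c1O | intermediate
6 | 3,3'-methylenebis(2,4,6-trihydroxy-5-propanoylbenzaldehyde) | CCC(=O)c1c(O)c(Cc2c(O)c(C=O)c(O)c(C(=O)CC)c2O)c(O)c(C=O)c1O | intermediate
7 | 3,3'-methylenebis[2,4,6-tris(benzyloxy)-5-propanoylbenzaldehyde] | O=Cc1c(OCc2ccccc2)c(Cc2c(OCc3ccccc3)c(C=O)c(OCc3ccccc3)c(C(=O)CC)c2OCc2ccccc2)c(OCc2ccccc2)c(C(=O)CC)c1OCc1ccccc1 | intermediate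
8 | hexa-O-benzyl diol (7 with both CHO as CH2OH) | OCc1c(OCc2ccccc2)c(Cc2c(OCc3ccccc3)c(CO)c(OCc3ccccc3)c(C(=O)CC)c2OCc2ccccc2)c(OCc2ccccc2)c(C(=O)CC)c1OCc1ccccc1 | intermediate
9 | hexa-O-benzyl bis(bromomethyl) core (8 with both CH2OH as CH2Br) | BrCc1c(OCc2ccccc2)c(Cc2c(OCc3ccccc3)c(CBr)c(OCc3ccccc3)c(C(=O)CC)c2OCc2ccccc2)c(OCc2ccccc2)c(C(=O)CC)c1OCc1ccccc1 | intermediate
10 | dimethyl 2,2-dimethylmalonate | COC(=O)C(C)(C)C(=O)OC | starting material
11 | 3-methoxy-2,2-dimethyl-3-oxopropanoic acid | COC(=O)C(C)(C)C(=O)O | intermediate
12 | methyl 3-chloro-2,2-dimethyl-3-oxopropanoate | COC(=O)C(C)(C)C(=O)Cl | intermediate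
13 | hex-3-yn-2-one | CCC#CC(C)=O | starting material
14 | propane-1,3-dithiol | SCCCS | starting material
15 | 1-(2-ethyl-1,3-dithian-2-yl)propan-2-one | CCC1(CC(C)=O)SCCCS1 | intermediate
16 | lithium enolate of 15 on the methyl side, CH2=C(OLi)– | CCC1(CC(=C)[O-])SCCCS1.[Li+] | intermediate
17 | methyl 6-(2-ethyl-1,3-dithian-2-yl)-2,2-dimethyl-3,5-dioxohexanoate | CCC1(CC(=O)CC(=O)C(C)(C)C(=O)OC)SCCCS1 | intermediate
18 | hexa-O-benzyl core with two dithiane-masked arms, each attached through chain C4 (diastereomer mixture at the two labile C4 centres) | CCC1(CC(=O)C(Cc2c(OCc3ccccc3)c(Cc3c(OCc4ccccc4)c(CC(C(=O)CC4(CC)SCCCS4)C(=O)C(C)(C)C(=O)OC)c(OCc4ccccc4)c(C(=O)CC)c3OCc3ccccc3)c(OCc3ccccc3)c(C(=O)CC)c2OCc2ccccc2)C(=O)C(C)(C)C(=O)OC)SCCCS1 | intermediate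
19 | hexa-O-benzyl core with two methyl 2,2-dimethyl-3,5,7-trioxononanoate arms attached through C4 (diastereomer and tautomer mixture) | CCC(=O)CC(=O)C(Cc1c(OCc2ccccc2)c(Cc2c(OCc3ccccc3)c(CC(C(=O)CC(=O)CC)C(=O)C(C)(C)C(=O)OC)c(OCc3ccccc3)c(C(=O)CC)c2OCc2ccccc2)c(OCc2ccccc2)c(C(=O)CC)c1OCc1ccccc1)C(=O)C(C)(C)C(=O)OC | intermediate
20 | tetrasodium salt of 21 (both enols of each terminal ring deprotonated) | CCC(=O)C1=C([O-])C(Cc2c(OCc3ccccc3)c(Cc3c(OCc4ccccc4)c(CC4=C([O-])C(C)(C)C(=O)C(C(=O)CC)=C4[O-])c(OCc4ccccc4)c(C(=O)CC)c3OCc3ccccc3)c(OCc3ccccc3)c(C(=O)CC)c2OCc2ccccc2)=C([O-])C(C)(C)C1=O.[Na+].[Na+].[Na+].[Na+] | intermediate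
21 | hexa-O-benzyl ether of the target | CCC(=O)C1=C(O)C(Cc2c(OCc3ccccc3)c(Cc3c(OCc4ccccc4)c(CC4=C(O)C(C)(C)C(=O)C(C(=O)CC)=C4O)c(OCc4ccccc4)c(C(=O)CC)c3OCc3ccccc3)c(OCc3ccccc3)c(C(=O)CC)c2OCc2ccccc2)=C(O)C(C)(C)C1=O | intermediate
22 | CNP0541376.0 | CCC(=O)C1=C(O)C(Cc2c(O)c(Cc3c(O)c(CC4=C(O)C(C)(C)C(=O)C(C(=O)CC)=C4O)c(O)c(C(=O)CC)c3O)c(O)c(C(=O)CC)c2O)=C(O)C(C)(C)C1=O | target

## Step count and risks

Total step count: 13.
Longest linear sequence: 9 steps (steps 1–5 and 10–13). Steps 6–9 build the arm in parallel.

**1. Step 12.**
- **What may go wrong:** crowding by the flanking benzyloxy groups may let only one arm close. It may also stall the system at reversible O-acylation, or give methoxide time to fragment the arm by retro-Claisen attack at C3.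
- **Fallback (sets out from 17, returns at 21):** the ring is closed on the free arm, where chain C4 is still unsubstituted, and the core is attached afterwards. Compound 17 is unmasked with PhI(OCOCF3)2 in aqueous MeCN to methyl 2,2-dimethyl-3,5,7-trioxononanoate F1. NaOMe in MeOH closes this by the same Dieckmann mode to 3,5-dihydroxy-6,6-dimethyl-2-propanoylcyclohexa-2,4-dien-1-one F2. The dianion of F2 (NaH, THF–DMF) is then C-benzylated at C4, its only free ring carbon, by dibromide 9, which gives 21.

**2. Step 11.**
- **What may go wrong:** the freshly released triketone may cyclodehydrate (C3 enol oxygen onto C7), or the iodane may over-oxidise the enolic chain.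
- **Fallback (sets out from 18, returns at 21):** the cyclodehydration is made the intended course. After dithiane cleavage the crude material is stirred with CF3CO2H in CH2Cl2, so that both arms end as 2-ethyl-4-pyranones in the stable, chromatographable hexa-O-benzyl bis(γ-pyrone) F3. KOH in aqueous MeOH–THF then adds hydroxide to the ethyl-bearing pyrone carbon and opens each ring to the triketone enolate, which is the classical alkaline opening of 2,6-dialkyl-4-pyranones. This enolate undergoes the same Claisen closure in the pot faster than the hindered ester is saponified, and acidification gives 21.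

**3. Step 10.**
- **What may go wrong:** the doubly ortho-flanked, readily ionised bromide may decompose before use, may alkylate the enolate on oxygen, or may attach only one arm.
- **Fallback (sets out from 8, returns at 18):** the halide is omitted, so step 5 is skipped. Diol 8 and β-diketone 17 are joined by Bi(OTf)3-catalysed dehydrative benzylation in MeNO2–CH2Cl2. This uses the same ease of ionisation through a stabilised benzylic cation, which the neutral enol captures at carbon. The fallback makes no new compound (F0).

Further compounds
F1 | step 12 | methyl 2,2-dimethyl-3,5,7-trioxononanoate | CCC(=O)CC(=O)CC(=O)C(C)(C)C(=O)OC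
F2 | step 12 | 3,5-dihydroxy-6,6-dimethyl-2-propanoylcyclohexa-2,4-dien-1-one | CCC(=O)C1=C(O)C=C(O)C(C)(C)C1=O
F3 | step 11 | hexa-O-benzyl bis(γ-pyrone), each benzylic CH2 on C5 of a 2-ethyl-6-(1-methoxy-2-methyl-1-oxopropan-2-yl)-4H-pyran-4-one | CCc1cc(=O)c(Cc2c(OCc3ccccc3)c(Cc3c(OCc4ccccc4)c(Cc4c(C(C)(C)C(=O)OC)oc(CC)cc4=O)c(OCc4ccccc4)c(C(=O)CC)c3OCc3ccccc3)c(OCc3ccccc3)c(C(=O)CC)c2OCc2ccccc2)c(C(C)(C)C(=O)OC)o1
F0 | step 10 | none | none
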